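**Plan**
- Retrosynthetic cuts: the two C7–aryl bonds (an ester plus two aryllithium equivalents), the a6–C(sp) bond (Sonogashira coupling at a phenol triflate), and the ring A bonds a4–a5 and a1–a2 (Michael–aldol annulation).
- Enabling feature: ring A carries, in a row, ring B on a4, the carboxyl-level carbon C7 on a5, a carbon that can be a ketone or phenol at a6, and methyl on a1. This is the aryl/ester/oxo/methyl order of the cyclohexenone formed from a 3-oxopentanoate and a cinnamaldehyde.
- Forward order: ring A is closed first as a cyclohexenone and dehydrogenated to a salicylate. Its hydroxyl becomes the triflate that takes the arylalkyne, the ester takes two 4-methoxyphenyl groups, and BBr3 frees four phenols while the carbinol dehydrates to the quinone methide.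
- Stereochemistry: the target has no stereocentre (the quinone methide ring is symmetric about its axis). The two sp3 centres made in the key step disappear on aromatisation.

Key step: step 1

Remark: ring A is labelled a1 (methyl-bearing carbon), a2 and a3 (CH), a4 (bears ring B), a5 (bears C7) and a6 (bears the alkyne). The chiral amine in step 1 is used only for its bulk, so the sp3 intermediates are handled as stereoisomer mixtures.

**Step 1**
Reactants: 1 ethyl 3-oxopentanoate; 2 (E)-4-methoxycinnamaldehyde
Product: 5 ethyl 6-(4-methoxyphenyl)-3-methyl-2-oxocyclohex-3-ene-1-carboxylate (stereoisomer mixture), via Michael adduct aldehyde 3 (not isolated), via aldol cyclohexanone 4 (not isolated)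
Conditions: (S)-α,α-diphenylprolinol trimethylsilyl ether (10 mol %), PhCO2H (10 mol %), toluene, rt; then p-TsOH·H2O (30 mol %), 80 °C
Reagents that add atoms: none
Why: The amine condenses with 2 to an iminium ion, the enol of 1 adds through its doubly activated C2 to the β-carbon (Michael addition, bond a5–a4) and hydrolysis gives aldehyde 3; p-TsOH then enolises the ethyl ketone toward C4, which attacks the aldehyde carbon (intramolecular aldol, bond a1–a2) to give 4, and loss of water gives the conjugated enone 5. The closest known reaction type is the amine-catalysed Michael addition of β-keto esters to enals followed by acid-mediated aldol condensation, a Robinson-type annulation to 2-cyclohexenones. The six-membered carbocycle closes in a 6-(enolendo)-exo-trig aldol addition. Two sp3 centres arise at a4 and a5, the first set by the shielded face of the iminium ion and the second epimerisable between two carbonyls, and neither needs control because step 2 removes both. The step needs conjugate instead of 1,2-addition (Knoevenagel condensation), which the bulky diphenyl(silyloxy)methyl arm of the amine secures by screening the iminium carbon, and it needs C2 as Michael donor and C4 as aldol donor, which the acidity order of 1 and the impossibility of a four-membered closure from C2 secure. The ethyl ester, unlike a tert-butyl ester, should survive the acid without decarboxylation, so the carboxyl carbon stays on a5.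

**Step 2**
Reactants: 5 ethyl 6-(4-methoxyphenyl)-3-methyl-2-oxocyclohex-3-ene-1-carboxylate
Product: 6 ethyl 2-hydroxy-6-(4-methoxyphenyl)-3-methylbenzoate
Conditions: DDQ (1.2 equiv), 1,4-dioxane, 90 °C
Reagents that add atoms: none
Why: Quinone dehydrogenation, in which the dienol form of the β-keto ester gives a hydride from a ring sp3 C–H to DDQ and the cation loses a proton, should be driven by the gain of aromaticity to the hydrogen-bonded salicylate, with the anisyl ring and ester untouched.

**Step 3**
Reactants: 6 ethyl 2-hydroxy-6-(4-methoxyphenyl)-3-methylbenzoate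
Product: 7 ethyl 6-(4-methoxyphenyl)-3-methyl-2-(trifluoromethanesulfonyloxy)benzoate
Conditions: Tf2O (1.3 equiv), pyridine (3 equiv), CH2Cl2, 0 °C → rt
Reagents that add atoms: trifluoromethanesulfonic anhydride, O=S(=O)(OS(=O)(=O)C(F)(F)F)C(F)(F)F
Why: O-Sulfonylation of a phenol with Tf2O and pyridine is routine for salicylates, the base breaking the hydrogen bond to the ester, and nothing else in 6 is nucleophilic.

**Step 4**
Reactants: 7 ethyl 6-(4-methoxyphenyl)-3-methyl-2-(trifluoromethanesulfonyloxy)benzoate; 8 4-ethynylanisole
Product: 9 ethyl 6-(4-methoxyphenyl)-2-[(4-methoxyphenyl)ethynyl]-3-methylbenzoate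
Conditions: 8 (1.5 equiv), PdCl2(PPh3)2 (5 mol %), CuI (10 mol %), Et3N, DMF, 80 °C, degassed
Reagents that add atoms: none
Why: In this Sonogashira coupling, oxidative addition of zerovalent palladium into the C–OTf bond is helped by the electron-withdrawing ortho ester, and transmetalation from the copper acetylide of 8 followed by reductive elimination should form the a6–C(sp) bond, the slim alkyne tolerating the two ortho neighbours.

**Step 5**
Reactants: 9 ethyl 6-(4-methoxyphenyl)-2-[(4-methoxyphenyl)ethynyl]-3-methylbenzoate; 10 4-bromoanisole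
Product: 13 bis(4-methoxyphenyl)[6-(4-methoxyphenyl)-2-[(4-methoxyphenyl)ethynyl]-3-methylphenyl]methanol, via 4-methoxyphenyllithium 11 (not isolated), via diaryl ketone 12 (not isolated)
Conditions: 10 (3.5 equiv), n-BuLi (3.4 equiv), THF, −78 °C; then 9, −78 °C → rt; aq NH4Cl at 0 °C
Reagents that add atoms: none
Why: Bromine–lithium exchange gives 11, whose first equivalent adds to the ester and expels ethoxide to give ketone 12 and whose second equivalent adds to that ketone (double addition of an organolithium to an ester), the linear alkynyl neighbour leaving the carbonyl open on one side and the cold quench keeping the alkoxide from adding to the alkyne.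

**Step 6**
Reactants: 13 bis(4-methoxyphenyl)[6-(4-methoxyphenyl)-2-[(4-methoxyphenyl)ethynyl]-3-methylphenyl]methanol
Product: 15 Selaginellin U, via tetraphenol carbinol 14 (not isolated)
Conditions: BBr3 (10 equiv), CH2Cl2, −78 °C → 0 °C; then ice-water
Reagents that add atoms: none
Why: BBr3 cleavage of the four aryl methyl ethers (boron coordination, then bromide attack on methyl) frees the phenols, and the bis(4-hydroxyphenyl)carbinol 14 ionises to a strongly stabilised trityl cation that loses a phenolic proton, so dehydration to the para-quinone methide (fuchsone formation) should follow on work-up; the cation is too stabilised to attack the unactivated position of ring B at low temperature.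

**Compound list**
1 | ethyl 3-oxopentanoate | CCC(=O)CC(=O)OCC | starting material
2 | (E)-4-methoxycinnamaldehyde | COc1ccc(/C=C/C=O)cc1 | starting material
3 | ethyl 2-[1-(4-methoxyphenyl)-3-oxopropyl]-3-oxopentanoate (stereoisomer mixture, Michael adduct) | CCC(=O)C(C(=O)OCC)C(CC=O)c1ccc(OC)cc1 | intermediate
4 | ethyl 4-hydroxy-6-(4-methoxyphenyl)-3-methyl-2-oxocyclohexane-1-carboxylate (stereoisomer mixture, aldol) | CCOC(=O)C1C(=O)C(C)C(O)CC1c1ccc(OC)cc1 | intermediate
5 | ethyl 6-(4-methoxyphenyl)-3-methyl-2-oxocyclohex-3-ene-1-carboxylate (stereoisomer mixture) | CCOC(=O)C1C(=O)C(C)=CCC1c1ccc(OC)cc1 | intermediate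
6 | ethyl 2-hydroxy-6-(4-methoxyphenyl)-3-methylbenzoate | CCOC(=O)c1c(O)c(C)ccc1-c1ccc(OC)cc1 | intermediate
7 | ethyl 6-(4-methoxyphenyl)-3-methyl-2-(trifluoromethanesulfonyloxy)benzoate | CCOC(=O)c1c(OS(=O)(=O)C(F)(F)F)c(C)ccc1-c1ccc(OC)cc1 | intermediate
8 | 4-ethynylanisole | C#Cc1ccc(OC)cc1 | starting material
9 | ethyl 6-(4-methoxyphenyl)-2-[(4-methoxyphenyl)ethynyl]-3-methylbenzoate | CCOC(=O)c1c(C#Cc2ccc(OC)cc2)c(C)ccc1-c1ccc(OC)cc1 | intermediate
10 | 4-bromoanisole | COc1ccc(Br)cc1 | starting material
11 | 4-methoxyphenyllithium | [Li]c1ccc(OC)cc1 | intermediate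
12 | (4-methoxyphenyl)[6-(4-methoxyphenyl)-2-[(4-methoxyphenyl)ethynyl]-3-methylphenyl]methanone | COc1ccc(cc1)C(=O)c1c(C#Cc2ccc(OC)cc2)c(C)ccc1-c1ccc(OC)cc1 | intermediate
13 | bis(4-methoxyphenyl)[6-(4-methoxyphenyl)-2-[(4-methoxyphenyl)ethynyl]-3-methylphenyl]methanol | COc1ccc(cc1)C(O)(c1ccc(OC)cc1)c1c(C#Cc2ccc(OC)cc2)c(C)ccc1-c1ccc(OC)cc1 | intermediate
14 | bis(4-hydroxyphenyl)[6-(4-hydroxyphenyl)-2-[(4-hydroxyphenyl)ethynyl]-3-methylphenyl]methanol | Cc1ccc(-c2ccc(O)cc2)c(C(O)(c2ccc(O)cc2)c2ccc(O)cc2)c1C#Cc1ccc(O)cc1 | intermediate
15 | Selaginellin U, 4-[(4-hydroxyphenyl)[6-(4-hydroxyphenyl)-2-[(4-hydroxyphenyl)ethynyl]-3-methylphenyl]methylidene]cyclohexa-2,5-dien-1-one | Cc1ccc(-c2ccc(O)cc2)c(C(=C2C=CC(=O)C=C2)c2ccc(O)cc2)c1C#Cc1ccc(O)cc1 | target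

**Totals**
Total step count: 6. Longest linear sequence: 6 steps (1 and 2 to 15).

**Steps most likely to fail**

Step 5. The aryl transfer may stop short: the crowded ester may resist attack, or the flanked ketone formed after the first addition may not take the second aryllithium. The fallback sets out from 9 and lowers the oxidation level so that each aryl group is added to a less hindered carbonyl. Reduction of 9 with i-Bu2AlH (CH2Cl2, −78 °C → 0 °C) should give [6-(4-methoxyphenyl)-2-[(4-methoxyphenyl)ethynyl]-3-methylphenyl]methanol F1. Oxidation with MnO2 (CH2Cl2, rt) should give 6-(4-methoxyphenyl)-2-[(4-methoxyphenyl)ethynyl]-3-methylbenzaldehyde F2. Addition of 4-methoxyphenylmagnesium bromide (THF, 0 °C) should give racemic (4-methoxyphenyl)[6-(4-methoxyphenyl)-2-[(4-methoxyphenyl)ethynyl]-3-methylphenyl]methanol F3. Dess–Martin periodinane then gives ketone 12, now isolated, and 11 in the presence of anhydrous CeCl3 (THF, −78 °C) adds to it, so the route is rejoined at 13.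

Step 6. Acid-driven side reactions may accompany the ether cleavage: addition of HBr or of the boron bromide across the electron-rich diarylalkyne, or Friedel–Crafts closure of the trityl cation onto ring B. The fallback sets out from 13 and removes the cation before the ethers are cleaved. Ionic hydrogenation (Et3SiH, CF3CO2H, CH2Cl2, 0 °C) should give the triarylmethane 1-[bis(4-methoxyphenyl)methyl]-6-(4-methoxyphenyl)-2-[(4-methoxyphenyl)ethynyl]-3-methylbenzene F4. Nucleophilic demethylation with MeMgI (neat, 160 °C) should give the leuco tetraphenol 4,4'-[[6-(4-hydroxyphenyl)-2-[(4-hydroxyphenyl)ethynyl]-3-methylphenyl]methylene]diphenol F5. Hydride abstraction from its triarylmethine C–H with DDQ (1 equiv, THF, 0 °C) should give the quinone methide, so the route is rejoined at 15.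

Step 4. Oxidative addition at the doubly ortho-flanked triflate may be slow, letting copper-mediated homocoupling of the alkyne and amine cleavage of the S–O bond of the triflate outrun the coupling. The fallback sets out from 7 and 8 and uses a copper-free and amine-free Stille alkynylation. Deprotonation of 8 with n-BuLi (THF, −78 °C) and quenching with Bu3SnCl should give tributyl[(4-methoxyphenyl)ethynyl]stannane F6. Coupling of F6 with 7 under Pd(PPh3)4 and LiCl in 1,4-dioxane at 100 °C rejoins the route at 9.

**Further compounds**
F1 | step 5 | [6-(4-methoxyphenyl)-2-[(4-methoxyphenyl)ethynyl]-3-methylphenyl]methanol | OCc1c(C#Cc2ccc(OC)cc2)c(C)ccc1-c1ccc(OC)cc1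
F2 | step 5 | 6-(4-methoxyphenyl)-2-[(4-methoxyphenyl)ethynyl]-3-methylbenzaldehyde | O=Cc1c(C#Cc2ccc(OC)cc2)c(C)ccc1-c1ccc(OC)cc1
F3 | step 5 | (4-methoxyphenyl)[6-(4-methoxyphenyl)-2-[(4-methoxyphenyl)ethynyl]-3-methylphenyl]methanol (racemic) | COc1ccc(cc1)C(O)c1c(C#Cc2ccc(OC)cc2)c(C)ccc1-c1ccc(OC)cc1
F4 | step 6 | 1-[bis(4-methoxyphenyl)methyl]-6-(4-methoxyphenyl)-2-[(4-methoxyphenyl)ethynyl]-3-methylbenzene | COc1ccc(cc1)C(c1ccc(OC)cc1)c1c(C#Cc2ccc(OC)cc2)c(C)ccc1-c1ccc(OC)cc1
F5 | step 6 | 4,4'-[[6-(4-hydroxyphenyl)-2-[(4-hydroxyphenyl)ethynyl]-3-methylphenyl]methylene]diphenol | Cc1ccc(-c2ccc(O)cc2)c(C(c2ccc(O)cc2)c2ccc(O)cc2)c1C#Cc1ccc(O)cc1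
F6 | step 4 | tributyl[(4-methoxyphenyl)ethynyl]stannane | CCCC[Sn](CCCC)(CCCC)C#Cc1ccc(OC)cc1
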